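**Retrosynthetic overview**
1. C1–C10 is cut last: the 10-membered carbocycle comes from an acyclic ynal by a visible-light, nickel-catalysed, exo-selective reductive alkyne–aldehyde macrocyclisation that also creates the C1 carbinol and the C10(14) methylene.
2. Before that, on the open chain: Yamaguchi angeloylation of C6–OH, after hydroxyl-directed epoxidation of the C4–C5 olefin (C4 and C5 set from C6).
3. C6–C7 is cut by a chromium-mediated allylation of an (E)-enal (from geranyl acetate) with an (S)-5-propargyl-3-(bromomethyl)butenolide; this sets C6 and C7 from C8 and turns the butenolide into the α-methylene-γ-lactone.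
4. The butenolide comes from (S)-epichlorohydrin (C8 bought): acetylide opening, ylide homologation to the allylic alcohol, acylation with 2-(bromomethyl)acrylic acid, ring-closing metathesis.
5. Ring order: butenolide (later the α-methylene lactone) → oxirane → 10-membered carbocycle.

Assumption: atoms are called C1–C15 by germacrane numbering (C1–C10 ring, C11–C13 lactone carbons on C7 with C12 the carbonyl, C14 on C10, C15 on C4); in this numbering the given SMILES is the (1S,4R,5R,6S,7R,8S) isomer with a Z (angeloyl) ester.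

**Route**

Step 1
Reactants: 1 (S)-epichlorohydrin; 2 ethynyltrimethylsilane
Product: 3 (2S)-1-chloro-5-(trimethylsilyl)pent-4-yn-2-ol
Conditions: 2, n-BuLi, THF, −78 °C; BF3·OEt2; then 1, −78 °C; H2O quench
Reagents that add atoms: none
Why: Yamaguchi alkynylation: the BF3-activated epoxide is opened by the lithium acetylide in an SN2 reaction at the unsubstituted ring carbon only, so the purchased stereocentre (the future C8) is not touched and the chloride is kept for the next step.

Step 2
Reactants: 3 (2S)-1-chloro-5-(trimethylsilyl)pent-4-yn-2-ol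
Product: 5 (3S)-6-(trimethylsilyl)hex-1-en-5-yn-3-ol, via alkynyl epoxide 4 (not isolated)
Conditions: Me3S+ I− (3.5 equiv), n-BuLi (3.3 equiv), THF, −10 °C → rt
Reagents that add atoms: trimethylsulfonium iodide, C[S+](C)C.[I-]
Why: Base closes the chlorohydrin to the terminal epoxide, dimethylsulfonium methylide opens it at CH2 (Corey–Chaykovsky-type attack) and the β-oxido sulfonium salt eliminates dimethyl sulfide, a known one-carbon homologation of epoxides to allylic alcohols in which no bond to the stereocentre is broken, so C8 stays S.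

Step 3
Reactants: 5 (3S)-6-(trimethylsilyl)hex-1-en-5-yn-3-ol; 6 2-(bromomethyl)prop-2-enoic acid
Product: 7 (3S)-6-(trimethylsilyl)hex-1-en-5-yn-3-yl 2-(bromomethyl)prop-2-enoate
Conditions: DCC, DMAP (5 mol %), CH2Cl2, 0 °C
Reagents that add atoms: none
Why: Steglich esterification at oxygen with retention at C8; the low temperature and small DMAP loading keep the allylic bromide from being alkylated.

Step 4
Reactants: 7 (3S)-6-(trimethylsilyl)hex-1-en-5-yn-3-yl 2-(bromomethyl)prop-2-enoate
Product: 8 (5S)-3-(bromomethyl)-5-[3-(trimethylsilyl)prop-2-yn-1-yl]furan-2(5H)-one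
Conditions: second-generation Hoveyda–Grubbs catalyst [RuCl2(H2IMes)(=CH–C6H4–2-OiPr)] (5 mol %), toluene, 80 °C, argon sparge
Reagents that add atoms: none
Why: Ring-closing metathesis between the vinyl group and the 1,1-disubstituted acrylate closes the butenolide (first ring) with loss of ethene, as known for methacrylates of allylic alcohols; the silyl cap keeps the alkyne out of enyne metathesis and C8 is not involved.

Step 5
Reactants: 9 geranyl acetate
Product: 12 (2E)-6,6-dimethoxy-3-methylhex-2-en-1-ol, via aldehyde 10 (not isolated), via acetal acetate 11 (not isolated)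
Conditions: O3 (1.0 equiv), CH2Cl2–MeOH, −78 °C; Me2S; p-TsOH·H2O (5 mol %), rt; then K2CO3 (0.3 equiv), rt
Reagents that add atoms: methanol, CO; ozone, [O-][O+]=O (its oxygen stays only in 10)
Why: Selective ozonolysis: ozone attacks the electron-rich 6,7-olefin rather than the 2,3-olefin deactivated by the allylic acetate, after which acid-catalysed acetalisation in methanol and base-catalysed transesterification of the acetate follow in the same pot; the 2E olefin comes unchanged from geranyl acetate.

Step 6
Reactants: 12 (2E)-6,6-dimethoxy-3-methylhex-2-en-1-ol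
Product: 13 (2E)-6,6-dimethoxy-3-methylhex-2-enal
Conditions: MnO2, CH2Cl2, rt
Reagents that add atoms: none
Why: Allylic alcohol oxidation with activated MnO2 stops at the enal and does not isomerise the 2E double bond or touch the acetal.

Step 7
Reactants: 8 (5S)-3-(bromomethyl)-5-[3-(trimethylsilyl)prop-2-yn-1-yl]furan-2(5H)-one; 13 (2E)-6,6-dimethoxy-3-methylhex-2-enal
Product: 14 (4S,5S)-4-[(1R,2E)-1-hydroxy-6,6-dimethoxy-3-methylhex-2-en-1-yl]-3-methylidene-5-[3-(trimethylsilyl)prop-2-yn-1-yl]oxolan-2-one
Conditions: CrCl2 (4 equiv), THF, 0 °C → rt; H2O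
Reagents that add atoms: none
Why: Nozaki–Hiyama (Barbier-type) allylation: divalent chromium turns the allylic bromide into an allylchromium species that adds 1,2 to the enal through a chair Zimmerman–Traxler transition state; because the γ-carbon is locked in the ring in the E-crotyl-like arrangement the C6/C7 relationship is anti, and the aldehyde bonds to the butenolide face opposite the C8 side chain (7,8-trans), so C6 and C7 are both set by the purchased C8 centre while the allyl shift creates the α-methylene lactone.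

Step 8
Reactants: 14 (4S,5S)-4-[(1R,2E)-1-hydroxy-6,6-dimethoxy-3-methylhex-2-en-1-yl]-3-methylidene-5-[3-(trimethylsilyl)prop-2-yn-1-yl]oxolan-2-one
Product: 15 (4S,5S)-4-{(S)-[(2R,3R)-3-(3,3-dimethoxypropyl)-3-methyloxiran-2-yl](hydroxy)methyl}-3-methylidene-5-[3-(trimethylsilyl)prop-2-yn-1-yl]oxolan-2-one
Conditions: mCPBA (1.1 equiv), CH2Cl2, −10 °C
Reagents that add atoms: mCPBA (3-chloroperoxybenzoic acid), OOC(=O)c1cccc(Cl)c1
Why: Hydroxyl-directed (Henbest) epoxidation of the only electron-rich olefin: in the conformer that avoids A(1,3) strain between C15 and the C6 substituents (C6–H in the olefin plane) the peracid is delivered from the face of the hydrogen-bonded OH, which gives the threo epoxy alcohol, i.e. the (4R,5R) oxirane; the α-methylene lactone and the silylalkyne are inert.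

Step 9
Reactants: 15 (4S,5S)-4-{(S)-[(2R,3R)-3-(3,3-dimethoxypropyl)-3-methyloxiran-2-yl](hydroxy)methyl}-3-methylidene-5-[3-(trimethylsilyl)prop-2-yn-1-yl]oxolan-2-one; 16 angelic acid
Product: 17 (S)-[(2R,3R)-3-(3,3-dimethoxypropyl)-3-methyloxiran-2-yl]{(2S,3R)-4-methylidene-5-oxo-2-[3-(trimethylsilyl)prop-2-yn-1-yl]oxolan-3-yl}methyl (2Z)-2-methylbut-2-enoate
Conditions: 16, 2,4,6-trichlorobenzoyl chloride, Et3N, toluene, rt; then 15, 75 °C
Reagents that add atoms: none
Why: Yamaguchi esterification through the mixed anhydride without a nucleophilic catalyst, conditions known to transfer the angeloyl group without Z to E isomerisation to the tiglate; the alcohol is never deprotonated, so neither Payne rearrangement nor translactonisation to C6 occurs and no stereocentre changes.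

Step 10
Reactants: 17 (S)-[(2R,3R)-3-(3,3-dimethoxypropyl)-3-methyloxiran-2-yl]{(2S,3R)-4-methylidene-5-oxo-2-[3-(trimethylsilyl)prop-2-yn-1-yl]oxolan-3-yl}methyl (2Z)-2-methylbut-2-enoate
Product: 19 (S)-[(2R,3R)-3-methyl-3-(3-oxopropyl)oxiran-2-yl][(2S,3R)-4-methylidene-5-oxo-2-(prop-2-yn-1-yl)oxolan-3-yl]methyl (2Z)-2-methylbut-2-enoate, via terminal alkyne 18 (not isolated)
Conditions: AgNO3 (10 mol %), acetone–H2O (4:1), rt; then PPTS (20 mol %), 45 °C
Reagents that add atoms: water, O
Why: Silver-catalysed protodesilylation frees the terminal alkyne and mild pyridinium-acid hydrolysis then unmasks the aldehyde from the dimethyl acetal, conditions under which the trisubstituted epoxide, the angelate and the α-methylene lactone survive; no stereocentre is involved.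

Step 11
Reactants: 19 (S)-[(2R,3R)-3-methyl-3-(3-oxopropyl)oxiran-2-yl][(2S,3R)-4-methylidene-5-oxo-2-(prop-2-yn-1-yl)oxolan-3-yl]methyl (2Z)-2-methylbut-2-enoate
Product: 20 CNP0104965.3 (1S,4R,5R,6S,7R,8S)-1-hydroxy-6-[(2Z)-2-methylbut-2-enoyloxy]-4,5-epoxygermacra-10(14),11(13)-dien-12,8-olide
Conditions: Ni(cod)2 (15 mol %), IPr* (1,3-bis[2,6-bis(diphenylmethyl)-4-methylphenyl]imidazol-2-ylidene, 15 mol %), 4CzIPN (2 mol %), Hantzsch ester (1.5 equiv), 2,4,6-collidinium triflate (20 mol %), THF (0.002 M, slow addition of 19), blue LEDs (450 nm), 25 °C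
Reagents that add atoms: none
Why: Proposed new method: a visible-light-driven, silane-free nickel/N-heterocyclic-carbene reductive ynal macrocyclisation — zerovalent nickel carrying the very bulky carbene couples alkyne and aldehyde by oxidative cyclisation with C–C bond formation at the internal alkyne carbon (exo mode, the steric steering known from the thermal nickel/carbene/hydrosilane ynal macrocyclisation, the closest known reaction), the oxanickelacycle is opened by protonation at oxygen and at the alkenyl–nickel bond, and the photocatalyst, reduced by the Hantzsch ester, returns divalent nickel to zerovalent nickel (the turnover mode of known photoredox cobalt- and nickel-catalysed intermolecular alkyne–aldehyde couplings), which closes the 10-membered ring, forms C1–C10 with the exocyclic methylene and releases the free alcohol; C1 is set by the existing centres, since the nickelacycle has to sit outside the forming ring and the C2–C3 bridge is expected to reach C1 only from the face anti to the C6 ester (a prediction, not a modelled result), which leads to the 1S alcohol, and cyclisation onto the α-methylene lactone is disfavoured because it would give a strained bridged bicycle.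

**Compound list**
1 | (S)-epichlorohydrin, (2S)-2-(chloromethyl)oxirane | ClC[C@@H]1CO1 | starting material
2 | ethynyltrimethylsilane | C#C[Si](C)(C)C | starting material
3 | (2S)-1-chloro-5-(trimethylsilyl)pent-4-yn-2-ol | ClC[C@@H](O)CC#C[Si](C)(C)C | intermediate
4 | trimethyl{3-[(2S)-oxiran-2-yl]prop-1-yn-1-yl}silane (not isolated) | C[Si](C)(C)C#CC[C@H]1CO1 | intermediate
5 | (3S)-6-(trimethylsilyl)hex-1-en-5-yn-3-ol | C=C[C@@H](O)CC#C[Si](C)(C)C | intermediate
6 | 2-(bromomethyl)prop-2-enoic acid | OC(=O)C(=C)CBr | starting material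
7 | (3S)-6-(trimethylsilyl)hex-1-en-5-yn-3-yl 2-(bromomethyl)prop-2-enoate | C=C[C@@H](OC(=O)C(=C)CBr)CC#C[Si](C)(C)C | intermediate
8 | (5S)-3-(bromomethyl)-5-[3-(trimethylsilyl)prop-2-yn-1-yl]furan-2(5H)-one | BrCC1=C[C@H](CC#C[Si](C)(C)C)OC1=O | intermediate
9 | geranyl acetate, (2E)-3,7-dimethylocta-2,6-dien-1-yl acetate | CC(C)=CCC/C(C)=C/COC(C)=O | starting material
10 | (2E)-3-methyl-6-oxohex-2-en-1-yl acetate (not isolated) | O=CCC/C(C)=C/COC(C)=O | intermediate
11 | (2E)-6,6-dimethoxy-3-methylhex-2-en-1-yl acetate (not isolated) | COC(OC)CC/C(C)=C/COC(C)=O | intermediate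
12 | (2E)-6,6-dimethoxy-3-methylhex-2-en-1-ol | COC(OC)CC/C(C)=C/CO | intermediate
13 | (2E)-6,6-dimethoxy-3-methylhex-2-enal | COC(OC)CC/C(C)=C/C=O | intermediate
14 | (4S,5S)-4-[(1R,2E)-1-hydroxy-6,6-dimethoxy-3-methylhex-2-en-1-yl]-3-methylidene-5-[3-(trimethylsilyl)prop-2-yn-1-yl]oxolan-2-one | C=C1C(=O)O[C@@H](CC#C[Si](C)(C)C)[C@@H]1[C@H](O)/C=C(\C)CCC(OC)OC | intermediate
15 | (4S,5S)-4-{(S)-[(2R,3R)-3-(3,3-dimethoxypropyl)-3-methyloxiran-2-yl](hydroxy)methyl}-3-methylidene-5-[3-(trimethylsilyl)prop-2-yn-1-yl]oxolan-2-one | C=C1C(=O)O[C@@H](CC#C[Si](C)(C)C)[C@@H]1[C@H](O)[C@H]2O[C@]2(C)CCC(OC)OC | intermediate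
16 | angelic acid, (2Z)-2-methylbut-2-enoic acid | C/C=C(/C)C(=O)O | starting material
17 | (S)-[(2R,3R)-3-(3,3-dimethoxypropyl)-3-methyloxiran-2-yl]{(2S,3R)-4-methylidene-5-oxo-2-[3-(trimethylsilyl)prop-2-yn-1-yl]oxolan-3-yl}methyl (2Z)-2-methylbut-2-enoate | C=C1C(=O)O[C@@H](CC#C[Si](C)(C)C)[C@@H]1[C@H](OC(=O)/C(C)=C\C)[C@H]2O[C@]2(C)CCC(OC)OC | intermediate
18 | (S)-[(2R,3R)-3-(3,3-dimethoxypropyl)-3-methyloxiran-2-yl][(2S,3R)-4-methylidene-5-oxo-2-(prop-2-yn-1-yl)oxolan-3-yl]methyl (2Z)-2-methylbut-2-enoate (not isolated) | C=C1C(=O)O[C@@H](CC#C)[C@@H]1[C@H](OC(=O)/C(C)=C\C)[C@H]2O[C@]2(C)CCC(OC)OC | intermediate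
19 | (S)-[(2R,3R)-3-methyl-3-(3-oxopropyl)oxiran-2-yl][(2S,3R)-4-methylidene-5-oxo-2-(prop-2-yn-1-yl)oxolan-3-yl]methyl (2Z)-2-methylbut-2-enoate | C=C1C(=O)O[C@@H](CC#C)[C@@H]1[C@H](OC(=O)/C(C)=C\C)[C@H]2O[C@]2(C)CCC=O | intermediate
20 | CNP0104965.3, (1S,4R,5R,6S,7R,8S)-1-hydroxy-6-[(2Z)-2-methylbut-2-enoyloxy]-4,5-epoxygermacra-10(14),11(13)-dien-12,8-olide | C=C1C(=O)O[C@H]2CC(=C)[C@@H](O)CC[C@@]3(C)O[C@@H]3[C@@H](OC(=O)/C(C)=C\C)[C@H]12 | target

**Step count and risks**

Total steps: 11. Longest linear sequence: 9 steps (1, 2, 3, 4, 7, 8, 9, 10, 11); steps 5 and 6 make the enal branch.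

Step 11 is the most likely to fail. The new photochemical macrocyclisation could close endo instead of exo, oligomerise, reduce the α-methylene lactone, or give the C1 epimer; the C1 outcome is argued from ring geometry only. The fallback uses known chemistry and sets out from 19: the ring is closed thermally with Ni(cod)2, IPr* and triethylsilane under slow addition in THF, the established nickel/carbene hydrosilane ynal macrocyclisation, which gives the C1 triethylsilyl ether of the target, silyl ether F6. HF·pyridine in THF then removes the silyl group and the route is rejoined at 20. The silyl-capped metallacycle also gives an independent chance at the C1 configuration.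

Step 4 is the second risk: ring-closing metathesis onto an electron-poor 1,1-disubstituted acrylate that also carries an allylic bromide may stall or decompose the catalyst. The fallback sets out from 5 and avoids metathesis. TBSCl and imidazole give the silyl ether F1. OsO4 (cat.) with NaIO4 cleaves the vinyl group to the α-silyloxy aldehyde F2. A Morita–Baylis–Hillman reaction with methyl acrylate and DABCO gives the adduct F3 as both carbinol epimers, which is harmless because that carbon becomes sp2. Aqueous HF in MeCN removes the TBS group and the freed C8 hydroxyl lactonises to the hydroxy lactone F4. PBr3 in Et2O at 0 °C then brominates with allylic transposition (SN2') and the route is rejoined at 8.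

Step 9 is the third risk: the hindered C6 alcohol may acylate slowly, and forcing conditions can isomerise the angelate to the tiglate. The fallback sets out from 15 and builds the Z olefin on the substrate instead of transferring it. DCC coupling with 2-[bis(2,2,2-trifluoroethoxy)phosphoryl]propanoic acid gives the phosphonate ester F5. A Still–Gennari olefination with acetaldehyde (KHMDS, 18-crown-6, THF, −78 °C) then forms the Z-trisubstituted double bond and the route is rejoined at 17.

**Further compounds**
F1 | step 4 | tert-butyldimethyl{[(3S)-6-(trimethylsilyl)hex-1-en-5-yn-3-yl]oxy}silane | C=C[C@@H](O[Si](C)(C)C(C)(C)C)CC#C[Si](C)(C)C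
F2 | step 4 | (2S)-2-[(tert-butyldimethylsilyl)oxy]-5-(trimethylsilyl)pent-4-ynal | O=C[C@@H](O[Si](C)(C)C(C)(C)C)CC#C[Si](C)(C)C
F3 | step 4 | methyl 2-{(2S)-2-[(tert-butyldimethylsilyl)oxy]-1-hydroxy-5-(trimethylsilyl)pent-4-yn-1-yl}prop-2-enoate (both C1 epimers) | COC(=O)C(=C)C(O)[C@@H](O[Si](C)(C)C(C)(C)C)CC#C[Si](C)(C)C
F4 | step 4 | (5S)-4-hydroxy-3-methylidene-5-[3-(trimethylsilyl)prop-2-yn-1-yl]oxolan-2-one (both C4 epimers) | C=C1C(O)[C@H](CC#C[Si](C)(C)C)OC1=O
F5 | step 9 | (S)-[(2R,3R)-3-(3,3-dimethoxypropyl)-3-methyloxiran-2-yl]{(2S,3R)-4-methylidene-5-oxo-2-[3-(trimethylsilyl)prop-2-yn-1-yl]oxolan-3-yl}methyl 2-[bis(2,2,2-trifluoroethoxy)phosphoryl]propanoate (both epimers at the phosphonate carbon) | C=C1C(=O)O[C@@H](CC#C[Si](C)(C)C)[C@@H]1[C@H](OC(=O)C(C)P(=O)(OCC(F)(F)F)OCC(F)(F)F)[C@H]2O[C@]2(C)CCC(OC)OC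
F6 | step 11 | (1S,4R,5R,6S,7R,8S)-6-[(2Z)-2-methylbut-2-enoyloxy]-1-(triethylsilyloxy)-4,5-epoxygermacra-10(14),11(13)-dien-12,8-olide | C=C1C(=O)O[C@H]2CC(=C)[C@@H](O[Si](CC)(CC)CC)CC[C@@]3(C)O[C@@H]3[C@@H](OC(=O)/C(C)=C\C)[C@H]12
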